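## Retrosynthetic overview

1. Building blocks: 2,5-dihydroxy-1,4-benzoquinone 1 supplies the ring and all four ring oxygens; pentadecanal 2 supplies the chain.
2. C3–CH2 bond: three-component reductive alkylation of 1 with 2, through alkylidene trione 3, gives 2,5-dihydroxy-3-pentadecyl-1,4-benzoquinone 4.
3. Key disconnection, made last: the O–CH3 bond of the C5 methoxy group. Compound 4 is methylated site-selectively on the vinylogous acid that carries no chain, through ion pair 5, to give target 6.
4. Rings: none is formed; the quinone ring is carried through from 1.

Assumption: the target has no stereocentre and no stereogenic double bond, so it is a single achiral compound and no enantiocontrol is needed; the side chain is read as unbranched pentadecyl (C15, C22H36O4).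

## Route

**Step 1**
Reactants: 1 2,5-dihydroxy-1,4-benzoquinone; 2 pentadecanal
Product: 4 2,5-dihydroxy-3-pentadecyl-1,4-benzoquinone, via alkylidene trione 3 (not isolated)
Conditions: 1 (2.0 equiv), Hantzsch ester (diethyl 1,4-dihydro-2,6-dimethylpyridine-3,5-dicarboxylate, 1.1 equiv), L-proline (20 mol%), EtOH, 40 °C, N2; 2 (1.0 equiv) added over 2 h, then 12 h
Reagents that add atoms: none
Why: Three-component reductive alkylation (Knoevenagel condensation followed by conjugate hydride transfer from the Hantzsch ester): the enolic C3 of 1 condenses with the proline-activated aldehyde to the electron-poor alkylidene 3, which the Hantzsch ester present from the start reduces before a second quinone can add to it, while the excess of 1 and the slow addition of 2 hold back 3,6-dialkylation; no stereocentre is formed.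

**Step 2 (key step)**
Reactants: 4 2,5-dihydroxy-3-pentadecyl-1,4-benzoquinone
Product: 6 2-hydroxy-5-methoxy-3-pentadecyl-1,4-benzoquinone, via isouronium quinonolate ion pair 5 (not isolated)
Conditions: O-methyl-N,N′-diisopropylisourea (0.95 equiv, added over 4 h), THF, 50 °C, 16 h
Reagents that add atoms: O-methyl-N,N′-diisopropylisourea, COC(=NC(C)C)NC(C)C
Why: Proposed new method: acidity-gated methyl transfer, in which the neutral isourea is protonated by the stronger of the two vinylogous carboxylic acids of 4, the chain-free O=C1–C6H=C5–OH unit (estimated about one pKa unit more acidic than the pentadecyl-bearing unit, by analogy with 2-hydroxy-1,4-naphthoquinone against its 3-methyl homologue), and the quinonolate of ion pair 5 then attacks the O-methyl group of its own isouronium counter-ion in an SN2 step that releases the urea; methylation at either oxygen of that unit gives 6 after tautomerisation, and because 6 is a weaker and more hindered acid the limiting reagent stays paired with unreacted 4, so the reaction should stop at the mono-ether; the closest known reaction is the esterification of carboxylic acids with O-alkylisoureas (and the promoter-free esterification with trichloroacetimidates), which to my knowledge has not been shown on 2,5-dihydroxyquinones or used to tell two vinylogous acids apart; no stereocentre is formed.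

## Compound list

1 | 2,5-dihydroxy-1,4-benzoquinone | O=C1C=C(O)C(=O)C=C1O | starting material
2 | pentadecanal | CCCCCCCCCCCCCCC=O | starting material
3 | 5-hydroxy-3-pentadecylidenecyclohex-5-ene-1,2,4-trione (E/Z mixture, geometry of no consequence) | CCCCCCCCCCCCCCC=C1C(=O)C(=O)C=C(O)C1=O | intermediate
4 | 2,5-dihydroxy-3-pentadecyl-1,4-benzoquinone | CCCCCCCCCCCCCCCC1=C(O)C(=O)C=C(O)C1=O | intermediate
5 | O-methyl-N,N′-diisopropylisouronium salt of the mono-anion of 4 (chain-free vinylogous acid deprotonated) | CCCCCCCCCCCCCCCC1=C(O)C(=O)C=C([O-])C1=O.COC(NC(C)C)=[NH+]C(C)C | intermediate
6 | 2-hydroxy-5-methoxy-3-pentadecyl-1,4-benzoquinone (achiral) | CCCCCCCCCCCCCCCC1=C(O)C(=O)C=C(OC)C1=O | target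

## Totals

Total step count: 2
Longest linear sequence: 2 steps (1 → 4 → 6)

## Steps most likely to fail

The route has only two steps, so both are ranked.

First, step 2 (the proposed new method). The risks are incomplete site selection (the isomeric ether on the chain-bearing side), some dimethylation late in the reaction, and a slow SN2 step with this weakly basic quinonolate. The fallback uses known chemistry and forms a different bond: acid-catalysed vinylogous Fischer etherification of 4 in methanol (MeOH, catalytic H2SO4, reflux, stopped at the mono-ether). Here methanol adds to ring carbon C5 and water leaves, so the ring C–O bond is made instead of the O–CH3 bond. Selection comes from sterics, since C5 is flanked by C6–H while the other enol carbon is flanked by the chain, and from the better conjugation of an unhindered, coplanar methoxy group. This fallback sets out from 4 and comes back to the route at 6; it makes no new compound (F0).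

Second, step 1. The risks are double alkylation at C3 and C6, Michael trapping of 3 by a second quinone, and separation of 4 from the excess of 1. The fallback inverts the order of the two bond formations so that only one enolic carbon is available. Starting from 1, brief acid-catalysed methanolysis (MeOH, catalytic HCl, room temperature, short reaction time) gives 2-hydroxy-5-methoxy-1,4-benzoquinone F1. Reductive alkylation of F1 with 2 (Hantzsch ester, L-proline, EtOH, 40 °C) then proceeds through 5-methoxy-3-pentadecylidenecyclohex-5-ene-1,2,4-trione F2 (not isolated) and can only occur at the carbon next to the free hydroxyl. This fallback sets out from 1 and comes back to the route at 6.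

## Further compounds

F1 | step 1 | 2-hydroxy-5-methoxy-1,4-benzoquinone | COC1=CC(=O)C(O)=CC1=O
F2 | step 1 | 5-methoxy-3-pentadecylidenecyclohex-5-ene-1,2,4-trione | CCCCCCCCCCCCCCC=C1C(=O)C(=O)C=C(OC)C1=O
F0 | step 2 | none | none
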